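The earlier runs and the new flask were generated by integration from invented constants; noise was put on by code.

- The pitfall is the bench rule that divides free monomer by the pre-initiator charged: at full conversion it gives 53.3 units per chain in north-west and 80.0 in north-east. It assumes that the whole charge begins chains at the start.

common to all: free monomer 0.80 M
- amber: pre-initiator 8.5 mM; run made earlier
- red: pre-initiator 9.6 mM; run made earlier
- north-west: pre-initiator 15 mM; time 10 min
- north-east: pre-initiator 10 mM; time 10 min

| run | time / min | monomer in chains / % | free monomer / % |
|---|---|---|---|
| amber | 0.833 | 1.3 | 99.4 |
| amber | 2.50 | 10.3 | 89.8 |
| amber | 5.00 | 35.0 | 64.9 |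
| amber | 8.00 | 63.4 | 36.7 |
| amber | 10.0 | 76.2 | 23.5 |
| red | 0.833 | 1.6 | 98.7 |
| red | 1.50 | 3.3 | 95.6 |
| red | 3.00 | 16.9 | 83.3 |
| red | 5.00 | 38.9 | 61.6 |
| red | 10.0 | 79.7 | 19.9 |

(each reading ± 0.3 percentage points)

1. which of the two ends with the longer chains by the average number of monomer units in a chain (chains begun, living or dead) ("neither" if they lie within 10%) (north-west / north-east / neither)
2. average number of monomer units in a chain (chains begun, living or dead) at the end, north-west
3. average number of monomer units in a chain (chains begun, living or dead) at the end, north-east

- the average divides the monomer in chains by the number of chains begun, living and dead together
- the numbers in the tables scatter by 0.3 percentage points (one standard deviation)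
- the earlier runs do not show the number of chains; that part of a forecast is a guess

- Both runs start slowly, an induction period. In amber, the slope of ln(charge/free monomer) reads 0.130 /min around 3.75 min and 0.203 /min around twice that time.
- We take the slope to follow the released share of a first-order pre-initiator. The later slope over the earlier, less one, is then the share unreleased at the earlier time, which gives a read half-life of 4.54 min.
- So we count the half-lives elapsed, the asked time divided by that half-life: 2.20. The rule needs this count to be large, but by this reading 21.8% of either charge stays unreleased, so we reckon with 78.3% of it released, and with that share as chains begun if each chain needs released pre-initiator.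
- Red against amber supports first-order scaling: the ln at the last reading stands in a ratio of 1.11, the charges in a ratio of 1.13.
- Scaling amber's ln by the charge, we reckon conversions of 92.2% for north-west and 81.8% for north-east. Counting every released part as a chain gives lengths of 62.8 and 83.6, north-east being longer.
- The forecast, with “Chain counts are inferred, assuming no hidden termination”, names north-east, with 63 for north-west and 84 for north-east.
- The flasks give 77.8 in north-west and 101 in north-east, so north-east ends longer.

    free monomer + initiator → living end + monomer in chains (k = 0.0652 /M/s)
    free monomer + living end → monomer in chains + living end, rate k2*[living end]*[free monomer] (k = 0.844 /M/s)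
    monomer in chains → over-reaction product (k = 5.58 × 10⁻⁶ /s)
    pre-initiator → initiator (k = 0.00196 /s)
    monomer in chains + living end → free monomer + living end, rate k5*[living end] as long as [monomer in chains] is above zero (k = 0.0339 /s)

- At the end of north-west, the living end stands at 61.1% of the pre-initiator charge, and 30.9% is still pre-initiator. Our released share, applied to the 89.1% in chains there, gives 60.7, less than the flask's 77.8. For north-west stopped at 2.5 min, our read half-life counts 0.551 half-lives, a reckoned released share of 31.7%, while that flask still holds 74.5% of its charge as pre-initiator. With its 17.3% in chains, that gives 29.1, less than the 41.7 that flask holds.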